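**Retrosynthetic overview**
Feature: ring B is a phloroglucinol ring. Its C1 carries the O-aryl bridge to ring A, C2 and C6 carry free OH, and only the C4 oxygen is sulfated. This pattern maps onto the chain ArO–CH2–CO–CH2–C(OPMB)=CH–CO2Me, with chain C6 = ring C1, chain C1 = ring C2 and chain C3–O = ring C4–O.
Late disconnections: the two O–SO3H bonds, made from the two phenols released from 4-methoxybenzyl (PMB) ethers, and three benzyl ethers on the hydroxyls that stay free.
Key disconnection: the ring B C1–C2 bond, formed by intramolecular Claisen condensation of enoate 15. Enoate 15 comes from 4-PMBO-2-pyrone 14 by methanolysis, and 14 from the acetoacetate dianion and N-methoxy-N-methyl amide 8.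
Ring A is bought as 1-bromo-3,5-difluorobenzene. Its three different oxygens are installed one at a time (two SNAr steps, one hydroxylation), so no statistical alkylation of phloroglucinol is needed.
Ring order: ring A (purchased), then a temporary 2-pyrone ring (closed in step 6, opened in step 8), then ring B (step 9).

Key step: step 9

Assumption: the target is drawn as the free bis(hydrogen sulfate). Aryl hydrogen sulfates are acid-labile, so both sulfate groups are carried as sodium salts and protonated only in the last operation, by cation exchange in the cold.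

**Step 1**
Reactants: 1 1-bromo-3,5-difluorobenzene; 2 benzyl alcohol
Product: 3 1-(benzyloxy)-3-bromo-5-fluorobenzene
Conditions: BnOH (1.05 equiv), KOt-Bu (1.0 equiv), DMF, 0 °C → rt
Reagents that add atoms: benzyl alcohol (2), OCc1ccccc1
Why: Nucleophilic aromatic substitution (SNAr, addition–elimination): fluoride is a far better leaving group than bromide in this mechanism, and once one inductively activating meta-fluorine has been exchanged for an alkoxy group the remaining C–F bond should react much more slowly, so one equivalent of alkoxide should stop at the mono-ether.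

**Step 2**
Reactants: 3 1-(benzyloxy)-3-bromo-5-fluorobenzene; 4 4-methoxybenzyl alcohol
Product: 5 1-(benzyloxy)-3-bromo-5-[(4-methoxybenzyl)oxy]benzene
Conditions: 4-MeOC6H4CH2OH (1.5 equiv), KOt-Bu (1.4 equiv), NMP, 100 °C
Reagents that add atoms: 4-methoxybenzyl alcohol (4), COc1ccc(CO)cc1
Why: Second SNAr on the remaining C–F bond, which needs a dipolar aprotic solvent and heat but is still helped by the inductive pull of the meta bromine and meta alkoxy group, while the C–Br bond and the benzyl ether should not be touched by the alkoxide.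

**Step 3**
Reactants: 5 1-(benzyloxy)-3-bromo-5-[(4-methoxybenzyl)oxy]benzene
Product: 6 3-(benzyloxy)-5-[(4-methoxybenzyl)oxy]phenol
Conditions: Pd2(dba)3 (2 mol %), t-BuXPhos (8 mol %), KOH, 1,4-dioxane–H2O, 100 °C; then 1 M HCl, 0 °C
Reagents that add atoms: potassium hydroxide, [K+].[OH-]
Why: Palladium-catalysed hydroxylation of an aryl bromide (C–O cross-coupling with hydroxide), in which the bulky biaryl phosphine favours C–O reductive elimination and holds back diaryl ether formation, and to which benzyl and 4-methoxybenzyl ethers are inert.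

**Step 4**
Reactants: 6 3-(benzyloxy)-5-[(4-methoxybenzyl)oxy]phenol; 7 2-chloro-N-methoxy-N-methylacetamide
Product: 8 2-{3-(benzyloxy)-5-[(4-methoxybenzyl)oxy]phenoxy}-N-methoxy-N-methylacetamide
Conditions: K2CO3, NaI (cat.), DMF, 50 °C
Reagents that add atoms: 2-chloro-N-methoxy-N-methylacetamide (7), CON(C)C(=O)CCl
Why: Williamson ether synthesis with Finkelstein activation: the phenoxide displaces halide from the primary α-halo amide by SN2, and the N-methoxy-N-methyl amide is not attacked by carbonate or phenoxide.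

**Step 5**
Reactants: 8 2-{3-(benzyloxy)-5-[(4-methoxybenzyl)oxy]phenoxy}-N-methoxy-N-methylacetamide; 9 methyl acetoacetate
Product: 12 methyl 6-{3-(benzyloxy)-5-[(4-methoxybenzyl)oxy]phenoxy}-3,5-dioxohexanoate, via acetoacetate sodium lithium dianion 10 (not isolated), via chelated tetrahedral adduct 11 (not isolated)
Conditions: 9 (1.5 equiv), NaH, THF, 0 °C; n-BuLi, 0 °C; then 8, THF, −78 → 0 °C; cold 1 M HCl
Reagents that add atoms: methyl acetoacetate (9), COC(=O)CC(C)=O
Why: Weinreb ketone synthesis with the γ-carbon of the acetoacetate dianion as nucleophile: the more reactive terminal carbanion adds to the amide, and chelate 11 survives until the quench, so that neither double addition nor protonation of unreacted dianion by the acidic triketide should occur.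

**Step 6**
Reactants: 12 methyl 6-{3-(benzyloxy)-5-[(4-methoxybenzyl)oxy]phenoxy}-3,5-dioxohexanoate
Product: 13 6-({3-(benzyloxy)-5-[(4-methoxybenzyl)oxy]phenoxy}methyl)-4-hydroxy-2H-pyran-2-one
Conditions: DBU (1.5 equiv), toluene, 90 °C; then 1 M HCl, 0 °C
Reagents that add atoms: none
Why: Base-mediated lactonisation of a 3,5-dioxo ester (O-acylation of the C5 enol by the ester, loss of methanol), the standard entry to 6-substituted 4-hydroxy-2-pyrones, which fixes chain C1 and chain C4 cis on what will become the C2=C3 double bond.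

**Step 7**
Reactants: 13 6-({3-(benzyloxy)-5-[(4-methoxybenzyl)oxy]phenoxy}methyl)-4-hydroxy-2H-pyran-2-one; 4 4-methoxybenzyl alcohol
Product: 14 6-({3-(benzyloxy)-5-[(4-methoxybenzyl)oxy]phenoxy}methyl)-4-[(4-methoxybenzyl)oxy]-2H-pyran-2-one
Conditions: 4-MeOC6H4CH2OH, PPh3, DIAD, THF, 0 °C → rt
Reagents that add atoms: 4-methoxybenzyl alcohol (4), COc1ccc(CO)cc1
Why: Mitsunobu reaction: the acidic vinylogous carboxylic acid OH of the 4-hydroxy-2-pyrone is a good pronucleophile and is alkylated on the C4 oxygen by the activated primary benzylic alcohol, which avoids the C3-alkylation and 2-alkoxy-4-pyrone formation seen with benzylic halides and base.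

**Step 8**
Reactants: 14 6-({3-(benzyloxy)-5-[(4-methoxybenzyl)oxy]phenoxy}methyl)-4-[(4-methoxybenzyl)oxy]-2H-pyran-2-one
Product: 15 methyl (E)-6-{3-(benzyloxy)-5-[(4-methoxybenzyl)oxy]phenoxy}-3-[(4-methoxybenzyl)oxy]-5-oxohex-2-enoate
Conditions: Mg(OMe)2 (2.5 equiv, commercial solution), MeOH, reflux; then AcOH, 0 °C
Reagents that add atoms: magnesium dimethoxide, [Mg+2].[O-]C.[O-]C; methanol, CO
Why: Magnesium methoxide methanolysis of a 4-alkoxy-2-pyrone (acyl–oxygen cleavage of the enol lactone), known for triacetic acid lactone ethers: methoxide attacks the magnesium-activated C2 carbonyl, the opened chain is kept deprotonated at C4 so that the equilibrium is pulled to the open form, and the E geometry is both inherited from the ring and the thermodynamically preferred one for 3-alkoxy-2-enoates.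

**Step 9**
Reactants: 15 methyl (E)-6-{3-(benzyloxy)-5-[(4-methoxybenzyl)oxy]phenoxy}-3-[(4-methoxybenzyl)oxy]-5-oxohex-2-enoate
Product: 16 2-{3-(benzyloxy)-5-[(4-methoxybenzyl)oxy]phenoxy}-5-[(4-methoxybenzyl)oxy]benzene-1,3-diol
Conditions: KOt-Bu (2.2 equiv), t-BuOH–1,4-dioxane (1:4), 0.02 M, degassed, Ar, rt → 100 °C; then cold 1 M HCl to pH 5
Reagents that add atoms: none
Why: The base first removes the most acidic proton at C4, but in that dienolate the charge runs into the ester, so it cannot close a carbocycle; proton exchange through t-BuOH gives the minor enolate at the aryloxymethyl carbon C6, which adds to the still neutral enoate carbonyl C1, methoxide leaves, and the cyclised keto form tautomerises at once to the resorcinol, held as its phenoxide. The closest known reaction type is the intramolecular Claisen (Dieckmann-type) condensation that turns 3,5-dioxohexanoates and the 3-alkoxy-5-oxohex-2-enoates obtained from triacetic acid lactone ethers into phloroglucinol and its monoethers; the aryloxy group on the nucleophilic carbon is the untested variable, and since it acidifies C6 by several pK units it should raise the share of the productive enolate and allow about 100 °C instead of the much harsher heating needed for a methyl terminus. Ring B closes in the 6-(enolendo)-exo-trig mode, forming the bond between ring B C1 (chain C6) and ring B C2 (chain C1). No stereocentre is created; the E double bond places ester and ketone arm on the same side, and rotation about C2–C3 in the C4 dienolate would feed any Z isomer back. The step needs C6 over C4 enolisation and C- over O-acylation: O-acylation only regenerates pyrone 14, which the released methoxide reopens, whereas C-acylation ends in an aromatic phenoxide that cannot revert, so all equilibria should drain into 16. The enol ether oxygen becomes the ring B C4 oxygen and stays marked by its 4-methoxybenzyl group, apart from the two new hydroxyls at C2 and C6.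

**Step 10**
Reactants: 16 2-{3-(benzyloxy)-5-[(4-methoxybenzyl)oxy]phenoxy}-5-[(4-methoxybenzyl)oxy]benzene-1,3-diol; 17 benzyl bromide
Product: 18 1,3-bis(benzyloxy)-2-{3-(benzyloxy)-5-[(4-methoxybenzyl)oxy]phenoxy}-5-[(4-methoxybenzyl)oxy]benzene
Conditions: BnBr (2.5 equiv), K2CO3, DMF, Ar, 50 °C
Reagents that add atoms: benzyl bromide (17), BrCc1ccccc1
Why: Williamson ether synthesis on both new phenols, with carbonate in DMF favouring O- over C-alkylation, which converts the air-sensitive resorcinol into a stable pentaether in which only the two future sulfate positions carry 4-methoxybenzyl groups.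

**Step 11**
Reactants: 18 1,3-bis(benzyloxy)-2-{3-(benzyloxy)-5-[(4-methoxybenzyl)oxy]phenoxy}-5-[(4-methoxybenzyl)oxy]benzene
Product: 19 3,5-bis(benzyloxy)-4-[3-(benzyloxy)-5-hydroxyphenoxy]phenol
Conditions: TFA (10 vol %), Et3SiH (10 equiv), CH2Cl2, 0 °C → rt; aq NaHCO3
Reagents that add atoms: none
Why: Acid-mediated SN1 cleavage of aryl 4-methoxybenzyl ethers with ionic hydrogenation of the released cation: dilute TFA ionises only the 4-methoxybenzyl ethers, the plain benzyl ethers being far slower, and a large excess of silane reduces the cation to 4-methylanisole before it can alkylate the electron-rich rings; an oxidative cleavage with DDQ is avoided because the freed ring B phenol is a 4-aryloxyphenol that is prone to quinone formation.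

**Step 12**
Reactants: 19 3,5-bis(benzyloxy)-4-[3-(benzyloxy)-5-hydroxyphenoxy]phenol
Product: 21 disodium 3,5-bis(benzyloxy)-4-[3-(benzyloxy)-5-(sulfonatooxy)phenoxy]phenyl sulfate, via bis(pyridinium) bis-sulfate 20 (not isolated)
Conditions: SO3·pyridine (6 equiv), pyridine, 40 °C; then aq NaHCO3, evaporation, reversed-phase chromatography
Reagents that add atoms: sulfur trioxide–pyridine complex, O=S(=O)([O-])[n+]1ccccc1; sodium hydrogen carbonate, [Na+].OC([O-])=O
Why: O-Sulfation of phenols with the sulfur trioxide–pyridine complex, which is mild enough not to sulfonate the rings at carbon and leaves benzyl ethers alone; exchange to the sodium salt removes pyridine, which would slow the later hydrogenolysis.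

**Step 13**
Reactants: 21 disodium 3,5-bis(benzyloxy)-4-[3-(benzyloxy)-5-(sulfonatooxy)phenoxy]phenyl sulfate
Product: 23 3,5-dihydroxy-4-[3-hydroxy-5-(sulfooxy)phenoxy]phenyl hydrogen sulfate (CNP0460023.0), via target disodium salt 22 (not isolated)
Conditions: H2 (1 atm), 10% Pd/C, MeOH–H2O, rt; filter; then Dowex 50WX8 (H+ form), H2O, 0–5 °C; lyophilise
Reagents that add atoms: none
Why: Catalytic hydrogenolysis of the three aryl benzyl ethers, to which aryl sulfate anions are inert in neutral medium, followed by cation exchange of sodium for protons in the cold to limit acid-catalysed loss of sulfate.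

**Compound list**
1 | 1-bromo-3,5-difluorobenzene | Fc1cc(F)cc(Br)c1 | starting material
2 | benzyl alcohol | OCc1ccccc1 | starting material
3 | 1-(benzyloxy)-3-bromo-5-fluorobenzene | Fc1cc(Br)cc(OCc2ccccc2)c1 | intermediate
4 | 4-methoxybenzyl alcohol | COc1ccc(CO)cc1 | starting material
5 | 1-(benzyloxy)-3-bromo-5-[(4-methoxybenzyl)oxy]benzene | COc1ccc(COc2cc(Br)cc(OCc3ccccc3)c2)cc1 | intermediate
6 | 3-(benzyloxy)-5-[(4-methoxybenzyl)oxy]phenol | COc1ccc(COc2cc(O)cc(OCc3ccccc3)c2)cc1 | intermediate
7 | 2-chloro-N-methoxy-N-methylacetamide | CON(C)C(=O)CCl | starting material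
8 | 2-{3-(benzyloxy)-5-[(4-methoxybenzyl)oxy]phenoxy}-N-methoxy-N-methylacetamide | CON(C)C(=O)COc1cc(OCc2ccccc2)cc(OCc2ccc(OC)cc2)c1 | intermediate
9 | methyl acetoacetate | COC(=O)CC(C)=O | starting material
10 | sodium lithium dianion of methyl acetoacetate | [Na+].[Li+].C=C([O-])C=C([O-])OC | intermediate (not isolated)
11 | chelated tetrahedral adduct of 10 and 8 (racemic, transient) | [Na+].[Li+].COC(=O)C=C([O-])CC([O-])(COc1cc(OCc2ccccc2)cc(OCc2ccc(OC)cc2)c1)N(C)OC | intermediate (not isolated)
12 | methyl 6-{3-(benzyloxy)-5-[(4-methoxybenzyl)oxy]phenoxy}-3,5-dioxohexanoate | COC(=O)CC(=O)CC(=O)COc1cc(OCc2ccccc2)cc(OCc2ccc(OC)cc2)c1 | intermediate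
13 | 6-({3-(benzyloxy)-5-[(4-methoxybenzyl)oxy]phenoxy}methyl)-4-hydroxy-2H-pyran-2-one | O=c1cc(O)cc(COc2cc(OCc3ccccc3)cc(OCc3ccc(OC)cc3)c2)o1 | intermediate
14 | 6-({3-(benzyloxy)-5-[(4-methoxybenzyl)oxy]phenoxy}methyl)-4-[(4-methoxybenzyl)oxy]-2H-pyran-2-one | COc1ccc(COc2cc(COc3cc(OCc4ccccc4)cc(OCc4ccc(OC)cc4)c3)oc(=O)c2)cc1 | intermediate
15 | methyl (E)-6-{3-(benzyloxy)-5-[(4-methoxybenzyl)oxy]phenoxy}-3-[(4-methoxybenzyl)oxy]-5-oxohex-2-enoate | COC(=O)/C=C(/OCc1ccc(OC)cc1)CC(=O)COc1cc(OCc2ccccc2)cc(OCc2ccc(OC)cc2)c1 | intermediate (key-step precursor)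
16 | 2-{3-(benzyloxy)-5-[(4-methoxybenzyl)oxy]phenoxy}-5-[(4-methoxybenzyl)oxy]benzene-1,3-diol | COc1ccc(COc2cc(O)c(Oc3cc(OCc4ccccc4)cc(OCc4ccc(OC)cc4)c3)c(O)c2)cc1 | intermediate (key-step product)
17 | benzyl bromide | BrCc1ccccc1 | starting material
18 | 1,3-bis(benzyloxy)-2-{3-(benzyloxy)-5-[(4-methoxybenzyl)oxy]phenoxy}-5-[(4-methoxybenzyl)oxy]benzene | COc1ccc(COc2cc(OCc3ccccc3)cc(Oc3c(OCc4ccccc4)cc(OCc4ccc(OC)cc4)cc3OCc3ccccc3)c2)cc1 | intermediate
19 | 3,5-bis(benzyloxy)-4-[3-(benzyloxy)-5-hydroxyphenoxy]phenol | Oc1cc(OCc2ccccc2)cc(Oc2c(OCc3ccccc3)cc(O)cc2OCc2ccccc2)c1 | intermediate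
20 | bis(pyridinium) 3,5-bis(benzyloxy)-4-[3-(benzyloxy)-5-(sulfonatooxy)phenoxy]phenyl sulfate | [O-]S(=O)(=O)Oc1cc(OCc2ccccc2)cc(Oc2c(OCc3ccccc3)cc(OS(=O)(=O)[O-])cc2OCc2ccccc2)c1.c1cc[nH+]cc1.c1cc[nH+]cc1 | intermediate (not isolated)
21 | disodium 3,5-bis(benzyloxy)-4-[3-(benzyloxy)-5-(sulfonatooxy)phenoxy]phenyl sulfate | [Na+].[Na+].[O-]S(=O)(=O)Oc1cc(OCc2ccccc2)cc(Oc2c(OCc3ccccc3)cc(OS(=O)(=O)[O-])cc2OCc2ccccc2)c1 | intermediate
22 | disodium 3,5-dihydroxy-4-[3-hydroxy-5-(sulfonatooxy)phenoxy]phenyl sulfate | [Na+].[Na+].[O-]S(=O)(=O)Oc1cc(O)cc(Oc2c(O)cc(OS(=O)(=O)[O-])cc2O)c1 | intermediate (not isolated)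
23 | 3,5-dihydroxy-4-[3-hydroxy-5-(sulfooxy)phenoxy]phenyl hydrogen sulfate (CNP0460023.0) | O=S(=O)(O)Oc1cc(O)cc(Oc2c(O)cc(OS(=O)(=O)O)cc2O)c1 | target

**Total step count:** 13. **Longest linear sequence:** 13 (1 → 23).

**Steps most likely to fail**

Step 9 (ring B closure). Enolisation may stay parked at C4, the chain may return to the pyrone by O-acylation faster than it is reopened, or the 4-methoxybenzyl enol ether may be lost at the temperature needed, so that ring B does not close.
The fallback makes the bridge oxygen by an Ullmann-type C–O coupling. It sets out from aryl bromide 5 and comes back at 18.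
- Commercial 2,4,6-trihydroxybenzaldehyde is alkylated with 4-methoxybenzyl chloride (1 equiv, K2CO3, acetone) at the para hydroxyl, the most acidic and least hydrogen-bonded one. This gives 2,6-dihydroxy-4-[(4-methoxybenzyl)oxy]benzaldehyde F1.
- Benzylation with 17 (K2CO3, DMF) gives 2,6-bis(benzyloxy)-4-[(4-methoxybenzyl)oxy]benzaldehyde F2.
- Baeyer–Villiger oxidation (mCPBA, CH2Cl2) gives 2,6-bis(benzyloxy)-4-[(4-methoxybenzyl)oxy]phenyl formate F3.
- Methanolysis (K2CO3, MeOH) gives 2,6-bis(benzyloxy)-4-[(4-methoxybenzyl)oxy]phenol F4.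
- Coupling of F4 with 5 (CuI, picolinic acid, K3PO4, DMSO, 100 °C), a catalyst system suited to hindered phenols, gives 18.

Step 11 (removal of both 4-methoxybenzyl groups). Ionisation sets a benzylic cation free next to two phloroglucinol-type rings. Ring C-alkylation may therefore compete with hydride capture, and some benzyl ether may be lost.
The fallback changes the protecting-group logic so that an oxidative cleavage without a free cation becomes tolerable. It sets out from 16 and comes back at 22.
- Acetylation of 16 (Ac2O, pyridine) gives 2-{3-(benzyloxy)-5-[(4-methoxybenzyl)oxy]phenoxy}-5-[(4-methoxybenzyl)oxy]-1,3-phenylene diacetate F5. Its ring B is deactivated towards both alkylation and quinone formation.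
- DDQ (CH2Cl2–pH 7 buffer, 0 °C) gives 2-[3-(benzyloxy)-5-hydroxyphenoxy]-5-hydroxy-1,3-phenylene diacetate F6.
- Sulfation as in step 12 gives disodium 3,5-diacetoxy-4-[3-(benzyloxy)-5-(sulfonatooxy)phenoxy]phenyl sulfate F7.
- Hydrogenolysis (H2, Pd/C, MeOH) gives disodium 3,5-diacetoxy-4-[3-hydroxy-5-(sulfonatooxy)phenoxy]phenyl sulfate F8.
- Methanolysis of the acetates (NaOMe cat., MeOH, 0 °C, Ar), to which aryl sulfate anions are stable, gives 22.

Step 8 (opening of the pyrone). Methoxide may add at pyrone C4 and exchange the 4-methoxybenzyloxy group for methoxy by addition–elimination, or the open chain may re-close to the pyrone on work-up.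
The fallback avoids the pyrone and builds the chain C4–C5 bond by a vinylogous acylation. It sets out from amide 8 and comes back at 15.
- Commercial methyl (E)-3-methoxybut-2-enoate is trans-etherified with 4 (PPTS cat., toluene, methanol distilled off) to methyl (E)-3-[(4-methoxybenzyl)oxy]but-2-enoate F9.
- Its lithium dienolate (LDA, THF, −78 °C) is a type of nucleophile that attacks carbonyl electrophiles through the γ-carbon. It is acylated with 8 and gives 15 after a cold quench.

**Further compounds**
F1 | step 9 | 2,6-dihydroxy-4-[(4-methoxybenzyl)oxy]benzaldehyde | COc1ccc(COc2cc(O)c(C=O)c(O)c2)cc1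
F2 | step 9 | 2,6-bis(benzyloxy)-4-[(4-methoxybenzyl)oxy]benzaldehyde | COc1ccc(COc2cc(OCc3ccccc3)c(C=O)c(OCc3ccccc3)c2)cc1
F3 | step 9 | 2,6-bis(benzyloxy)-4-[(4-methoxybenzyl)oxy]phenyl formate | COc1ccc(COc2cc(OCc3ccccc3)c(OC=O)c(OCc3ccccc3)c2)cc1
F4 | step 9 | 2,6-bis(benzyloxy)-4-[(4-methoxybenzyl)oxy]phenol | COc1ccc(COc2cc(OCc3ccccc3)c(O)c(OCc3ccccc3)c2)cc1
F5 | step 11 | 2-{3-(benzyloxy)-5-[(4-methoxybenzyl)oxy]phenoxy}-5-[(4-methoxybenzyl)oxy]-1,3-phenylene diacetate | COc1ccc(COc2cc(OC(C)=O)c(Oc3cc(OCc4ccccc4)cc(OCc4ccc(OC)cc4)c3)c(OC(C)=O)c2)cc1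
F6 | step 11 | 2-[3-(benzyloxy)-5-hydroxyphenoxy]-5-hydroxy-1,3-phenylene diacetate | CC(=O)Oc1cc(O)cc(OC(C)=O)c1Oc1cc(O)cc(OCc2ccccc2)c1
F7 | step 11 | disodium 3,5-diacetoxy-4-[3-(benzyloxy)-5-(sulfonatooxy)phenoxy]phenyl sulfate | [Na+].[Na+].CC(=O)Oc1cc(OS(=O)(=O)[O-])cc(OC(C)=O)c1Oc1cc(OS(=O)(=O)[O-])cc(OCc2ccccc2)c1
F8 | step 11 | disodium 3,5-diacetoxy-4-[3-hydroxy-5-(sulfonatooxy)phenoxy]phenyl sulfate | [Na+].[Na+].CC(=O)Oc1cc(OS(=O)(=O)[O-])cc(OC(C)=O)c1Oc1cc(O)cc(OS(=O)(=O)[O-])c1
F9 | step 8 | methyl (E)-3-[(4-methoxybenzyl)oxy]but-2-enoate | COC(=O)/C=C(\C)OCc1ccc(OC)cc1
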